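**Assumption:** the SMILES is read as (S) at the acetoxy carbon (C10), (R) at the free carbinol, (S) at the lactone quaternary carbon, and both trisubstituted alkenes E. Shi's D‑fructose‑derived ketone, (R)‑Me‑CBS, BaI2 and isoprene monoxide are treated as purchasable reagents.

## Retrosynthetic overview

1. The γ‑lactone and free carbinol come last, from acid‑triggered 5‑exo opening of a (2R,3R)‑γ,δ‑epoxy tert‑butyl ester, with inversion at the tertiary carbon; until then the epoxide masks the secondary OH.
2. The C10 acetate comes from CBS reduction of a skipped enone, itself made by α‑selective allylbarium addition (C9–C10 bond) of a furyl allylic chloride to an epoxy‑enal, then oxidation.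
3. The epoxy‑enal comes from geranyl acetate: SeO2 oxidation of the E‑methyl, bromide, tert‑butyl acetate enolate alkylation, then Shi epoxidation, which sets both lactone‑side stereocentres.
4. The furyl allylic chloride comes from 3‑furylmethyl Grignard and isoprene monoxide (Cu‑catalysed SN2′).
5. Ring order: the furan is bought; the oxirane is formed at step 7 (temporary); the γ‑lactone is formed in the last step.

## Forward route

**Step 1**
Reactants: 1, furan‑3‑ylmethanol
Product: 2, 3‑(chloromethyl)furan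
Conditions: MsCl, s‑collidine, LiCl, DMF, 0 °C; use crude
Reagents that add atoms: lithium chloride, [Li+].[Cl-]
Why: In situ mesylate displaced by chloride (SN2, Collington–Meyers) under non‑acidic conditions that the furan tolerates.

**Step 2**
Reactants: 2, 3‑(chloromethyl)furan; 3, 2‑methyl‑2‑vinyloxirane (isoprene monoxide, racemic)
Product: 4, (2E)‑5‑(furan‑3‑yl)‑2‑methylpent‑2‑en‑1‑ol
Conditions: Mg, THF, 0 °C; then CuI (10 mol %), 3, THF, −30 °C
Reagents that add atoms: 3, C=CC1(C)CO1 (Mg and Cu leave nothing)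
Why: Cu‑catalysed SN2′ opening of the vinyl oxirane by 3‑furylmethylmagnesium chloride gives the trisubstituted allylic alcohol, mainly E (about 9:1 expected; minor Z removed by chromatography).

**Step 3**
Reactants: 4
Product: 5, 3‑[(3E)‑5‑chloro‑4‑methylpent‑3‑en‑1‑yl]furan
Conditions: MsCl, s‑collidine, LiCl, DMF, 0 °C
Reagents that add atoms: lithium chloride, [Li+].[Cl-]
Why: Collington–Meyers allylic chlorination is a direct SN2 process, so there is no allylic transposition or loss of E geometry.

**Step 4**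
Reactants: 6, geranyl acetate
Product: 7, (2E,6E)‑8‑hydroxy‑3,7‑dimethylocta‑2,6‑dien‑1‑yl acetate
Conditions: SeO2 (cat.), t‑BuOOH, salicylic acid (cat.), CH2Cl2, rt; then NaBH4, MeOH, 0 °C
Reagents that add atoms: selenium dioxide, O=[Se]=O, with tert‑butyl hydroperoxide, CC(C)(C)OO (one O)
Why: Sharpless SeO2 allylic oxidation (ene/[2,3]) is selective for the E‑methyl of the distal, electron‑rich alkene; NaBH4 returns any over‑oxidised enal to the alcohol.

**Step 5**
Reactants: 7
Product: 8, (2E,6E)‑8‑bromo‑3,7‑dimethylocta‑2,6‑dien‑1‑yl acetate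
Conditions: CBr4, PPh3, CH2Cl2, 0 °C
Reagents that add atoms: carbon tetrabromide, BrC(Br)(Br)Br
Why: Appel bromination of the primary allylic alcohol under neutral conditions leaves the acetate and both E alkenes intact.

**Step 6**
Reactants: 8; 9, tert‑butyl acetate
Product: 10, tert‑butyl (4E,8E)‑10‑acetoxy‑4,8‑dimethyldeca‑4,8‑dienoate
Conditions: LDA, 9, THF, −78 °C; then 8, −78 °C; AcOH quench at −78 °C
Reagents that add atoms: 9, CC(=O)OC(C)(C)C
Why: SN2 alkylation of the lithium ester enolate by the reactive allylic bromide; at −78 °C this should outpace Claisen attack on the acetate, and the E geometry is untouched.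

**Step 7**
Reactants: 10
Product: 11, tert‑butyl 3‑[(2R,3R)‑3‑[(3E)‑5‑acetoxy‑3‑methylpent‑3‑en‑1‑yl]‑2‑methyloxiran‑2‑yl]propanoate
Conditions: D‑fructose‑derived Shi ketone (30 mol %), Oxone, K2CO3, Bu4NHSO4, MeCN–DMM / aq. borate–EDTA (pH about 10.5), 0 °C
Reagents that add atoms: Oxone (potassium peroxymonosulfate), [K+].[O-]S(=O)(=O)OO (one O)
Why: Shi epoxidation (chiral dioxirane, spiro transition state) of the electron‑rich E‑trisubstituted alkene gives the (R,R)‑oxirane, the same face as in the stilbene and 1‑phenylcyclohexene precedents; the alkene next to the allylic acetate is deactivated.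

**Step 8**
Reactants: 11
Product: 12, tert‑butyl 3‑[(2R,3R)‑3‑[(3E)‑5‑hydroxy‑3‑methylpent‑3‑en‑1‑yl]‑2‑methyloxiran‑2‑yl]propanoate
Conditions: K2CO3, MeOH, 0 °C to rt
Reagents that add atoms: none
Why: Mild methanolysis removes only the acetate; the tert‑butyl ester and trisubstituted epoxide are inert to carbonate/methanol.

**Step 9**
Reactants: 12
Product: 13, tert‑butyl 3‑[(2R,3R)‑2‑methyl‑3‑[(3E)‑3‑methyl‑5‑oxopent‑3‑en‑1‑yl]oxiran‑2‑yl]propanoate
Conditions: MnO2, CH2Cl2, rt
Reagents that add atoms: none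
Why: MnO2 oxidises the allylic alcohol chemoselectively to the E‑enal without touching the epoxide or ester.

**Step 10**
Reactants: 5; 13
Product: 14, tert‑butyl 3‑[(2R,3R)‑3‑[(3E,7E)‑10‑(furan‑3‑yl)‑5‑hydroxy‑3,7‑dimethyldeca‑3,7‑dien‑1‑yl]‑2‑methyloxiran‑2‑yl]propanoate (about 1:1 at C5′)
Conditions: active Ba (BaI2 + 2 Li biphenylide, THF, rt); 5, −78 °C; then 13, −78 °C; NH4Cl quench at −78 °C
Reagents that add atoms: none beyond 5 and 13
Why: Yamamoto allylbarium addition is α‑selective (linear product, C9–C10 bond) with retention of the allyl E geometry and 1,2‑selective on enals; the new carbinol is unselective and is corrected in steps 11–12.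

**Step 11**
Reactants: 14
Product: 15, tert‑butyl 3‑[(2R,3R)‑3‑[(3E,7E)‑10‑(furan‑3‑yl)‑3,7‑dimethyl‑5‑oxodeca‑3,7‑dien‑1‑yl]‑2‑methyloxiran‑2‑yl]propanoate
Conditions: Dess–Martin periodinane, NaHCO3, CH2Cl2, 0 °C; use promptly
Reagents that add atoms: none
Why: Buffered, near‑neutral DMP oxidation converges both epimers to the enone without moving the β,γ‑alkene into conjugation or opening the epoxide.

**Step 12**
Reactants: 15
Product: 16, tert‑butyl 3‑[(2R,3R)‑3‑[(3E,5S,7E)‑10‑(furan‑3‑yl)‑5‑hydroxy‑3,7‑dimethyldeca‑3,7‑dien‑1‑yl]‑2‑methyloxiran‑2‑yl]propanoate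
Conditions: (R)‑Me‑CBS (0.5 equiv), catecholborane, toluene, −78 °C
Reagents that add atoms: none (hydride only)
Why: Corey–Bakshi–Shibata reduction with the β,β‑disubstituted alkenyl group as the large substituent; the (R)‑catalyst delivers hydride to give the (S)‑allylic alcohol, and catecholborane at −78 °C gives 1,2‑reduction without hydroboration.

**Step 13**
Reactants: 16
Product: 17, tert‑butyl 3‑[(2R,3R)‑3‑[(3E,5S,7E)‑5‑acetoxy‑10‑(furan‑3‑yl)‑3,7‑dimethyldeca‑3,7‑dien‑1‑yl]‑2‑methyloxiran‑2‑yl]propanoate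
Conditions: Ac2O, Et3N, DMAP (cat.), CH2Cl2, 0 °C
Reagents that add atoms: acetic anhydride, CC(=O)OC(C)=O
Why: DMAP‑catalysed O‑acylation of the only free hydroxyl (the second is still masked as the epoxide), with retention at C10.

**Step 14**
Reactants: 17
Product: 18, 10‑acetylirciformonin B, (1R,4E,6S,8E)‑11‑(furan‑3‑yl)‑1‑hydroxy‑4,8‑dimethyl‑1‑[(2S)‑2‑methyl‑5‑oxooxolan‑2‑yl]undeca‑4,8‑dien‑6‑yl acetate
Conditions: CSA (0.2 equiv), CH2Cl2, 0 °C to rt (isobutylene lost)
Reagents that add atoms: none
Why: Acid‑catalysed 5‑exo epoxide opening by the ester carbonyl at the tertiary carbon with inversion (R to S), then E1 loss of the tert‑butyl group, gives the γ‑lactone; the epoxide oxygen stays on the secondary carbon as the (R)‑alcohol.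

## Compound list

1 | furan‑3‑ylmethanol | OCc1ccoc1 | starting material
2 | 3‑(chloromethyl)furan | ClCc1ccoc1 | intermediate
3 | 2‑methyl‑2‑vinyloxirane (racemic) | C=CC1(C)CO1 | starting material
4 | (2E)‑5‑(furan‑3‑yl)‑2‑methylpent‑2‑en‑1‑ol | OC/C(C)=C/CCc1ccoc1 | intermediate
5 | 3‑[(3E)‑5‑chloro‑4‑methylpent‑3‑en‑1‑yl]furan | ClC/C(C)=C/CCc1ccoc1 | intermediate
6 | geranyl acetate | CC(=O)OC/C=C(\C)CCC=C(C)C | starting material
7 | (2E,6E)‑8‑hydroxy‑3,7‑dimethylocta‑2,6‑dien‑1‑yl acetate | CC(=O)OC/C=C(\C)CC/C=C(\C)CO | intermediate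
8 | (2E,6E)‑8‑bromo‑3,7‑dimethylocta‑2,6‑dien‑1‑yl acetate | CC(=O)OC/C=C(\C)CC/C=C(\C)CBr | intermediate
9 | tert‑butyl acetate | CC(=O)OC(C)(C)C | starting material
10 | tert‑butyl (4E,8E)‑10‑acetoxy‑4,8‑dimethyldeca‑4,8‑dienoate | CC(=O)OC/C=C(\C)CC/C=C(\C)CCC(=O)OC(C)(C)C | intermediate
11 | (2R,3R)‑epoxy acetate | CC(=O)OC/C=C(\C)CC[C@H]1O[C@]1(C)CCC(=O)OC(C)(C)C | intermediate
12 | (2R,3R)‑epoxy allylic alcohol | OC/C=C(\C)CC[C@H]1O[C@]1(C)CCC(=O)OC(C)(C)C | intermediate
13 | (2R,3R)‑epoxy (E)‑enal | O=C/C=C(\C)CC[C@H]1O[C@]1(C)CCC(=O)OC(C)(C)C | intermediate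
14 | coupled allylic alcohol, C5′ epimers | OC(/C=C(\C)CC[C@H]1O[C@]1(C)CCC(=O)OC(C)(C)C)C/C(C)=C/CCc1ccoc1 | intermediate
15 | skipped enone | O=C(/C=C(\C)CC[C@H]1O[C@]1(C)CCC(=O)OC(C)(C)C)C/C(C)=C/CCc1ccoc1 | intermediate
16 | (5′S)‑allylic alcohol | O[C@H](/C=C(\C)CC[C@H]1O[C@]1(C)CCC(=O)OC(C)(C)C)C/C(C)=C/CCc1ccoc1 | intermediate
17 | (5′S)‑acetate epoxy ester | CC(=O)O[C@H](/C=C(\C)CC[C@H]1O[C@]1(C)CCC(=O)OC(C)(C)C)C/C(C)=C/CCc1ccoc1 | intermediate
18 | 10‑acetylirciformonin B | CC(=O)O[C@H](/C=C(\C)CC[C@@H](O)[C@]1(C)CCC(=O)O1)C/C(C)=C/CCc1ccoc1 | target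

## Totals and risks

Total steps: 14. Longest linear sequence: 11 (geranyl acetate to target, steps 4–14); the furyl fragment is a 3‑step branch.

Steps most likely to fail:

1. **Step 10, allylbarium coupling.** Risks are preparing the active barium and the tolerance of the epoxide (LiI is present) and ester. Fallback: reverse the polarity at C10. Convert allylic acetate 11 to the allylic phenyl sulfone (Pd(0), PhSO2Na), alkylate its α‑anion with the allylic bromide analogue of 5, then oxidatively desulfonylate (base, MoOPH) to reach enone 15 directly.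

2. **Step 12, CBS reduction.** The skipped dienone 15 can isomerise, and steric differentiation between the alkenyl and methallyl‑type substituents may give only moderate selectivity. Fallback: set C10 during bond formation by disconnecting C10–C11 instead. Couple an East (E)‑vinyl iodide (from 4‑pentyn‑1‑ol by carboalumination/iodination, oxidation, isopropenyl Grignard, Johnson–Claisen and Shi epoxidation, using the catalyst enantiomer that gives the (R,R)‑oxirane) with (E)‑6‑(furan‑3‑yl)‑3‑methylhex‑3‑enal in a catalytic asymmetric Ni/Cr (Nozaki–Hiyama–Kishi) reaction, avoiding the ketone.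

3. **Step 14, acid lactonisation.** The allylic acetate and furan are acid‑sensitive, and clean inversion at the tertiary carbon is required. Fallback: lactonise directly after step 7 (11 to the hydroxy‑lactone), protect the carbinol as a TES ether, carry it through steps 8–13, and finish with HF·pyridine desilylation; this adds two steps but gives a non‑acidic endgame.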